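**Numbering.** Ring carbons are C1–C10 as in the target: Z-C1=C10, E-C4=C5, methyls on C4 and C10, oxygens on C6–C9. The lactone carbons are C11 (on C7), C12 (carbonyl) and C13 (methylene). The target is (6S,7R,8S,9S).

## The problem

The target is a ten-membered carbocycle with a Z-trisubstituted C1=C10 olefin and an E-trisubstituted C4=C5 olefin, and an α-methylene-γ-butyrolactone (O6–C12–C11=C13) is fused across C6–C7. Four contiguous oxygenated stereocentres (C6–C9) lie on one edge of the ring; C7 is a fully substituted carbinol that also carries C11, and only O9 is acylated. In the zigzag sense O6/O7 are anti, O7/O8 syn and O8/O9 anti, and since there is no stereocentre outside this tetrad the absolute configuration has to be imported. Once C6 and C7 are fixed together, C7 can steer C8 (Felkin–Anh addition to a C8 carbonyl) and C8 can steer C9 (chelate-controlled reduction). The 1,5-diene rearranges to a divinylcyclohexane on heating and cyclises across the ring with acid. The methylene lactone takes up thiols, amines and hydride, and the isobutyrate migrates to a neighbouring free hydroxyl under base. Closing a ten-membered ring end to end is slow and strained, and two trisubstituted olefins of opposite geometry must be right. The enabling feature is that O–C9–C8–C7–C6–C5=C4 is an oxy-Cope retron, and that C9, C10, C1, C2, C3 and C4 can be the atoms of a cyclohexene that already holds the Z-olefin.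

## Retrosynthesis

**33 ⇒ 32 ⇒ 31.** Only O–protecting-group bonds are cut. O8 must be blocked while the lactone is made, because it is as well placed as O6 to lactonise, and O7 is kept masked so that no four-membered lactone can compete. A silyl ether on O8 and a methoxymethyl ether on O7 are both removable without base or protic acid.

**31 ⇒ 30.** The C11–C12 and C12–O6 bonds are cut, with C12 supplied as carbon monoxide. An ethynyl group on C7 then carries C11 and C13 inertly through the whole synthesis. The neighbouring choice, oxidising an isopropenyl methyl group, would compete with four ring allylic positions. The forward step needs O6 as the only free hydroxyl and C–C bond formation at the internal alkyne carbon.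

**30 ⇒ 29 ⇒ 28 ⇒ 27.** These are functional-group changes on O6, O8 and O9. The 8,9-diol 27 is acylated at the less hindered allylic O9; O8, beside the quaternary C7, is then silylated and the O6 benzyl-type ether is removed oxidatively.

**27 ⇒ 25 ⇒ 24 ⇒ 23 ⇒ 21.** The C9–H, C8–H and C8–O bonds are cut. Direct oxygenation of the C8 enolate is not trusted for configuration: an electrophile entering anti to the C6–C7 ring bond is expected to place O8 on the wrong side. C8 is therefore oxidised to the carbonyl level (23, then dione 24), and hydride is brought in anti to the C7–O bond to give 25. Zinc chelation between O8 and the C9 carbonyl then sets C9 (27). The price is two extra steps; the gain is that both centres follow standard acyclic models.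

**21 ⇒ 18 (key).** The C6–C7 bond is cut and C4–C9 re-formed, so the ten-membered dienone becomes a 1,2-dialkenylcyclohexenol. This removes the medium ring, the E-olefin and two stereocentres at once. The cost is one quaternary stereocentre (C4) and two enol ethers of defined geometry. The forward reaction needs a chair transition state and an enolate that survives until it is protonated.

**18 ⇒ 11 + 15.** The C8–C9 bond is cut, which is the convergent point. An alkenyl-cerium reagent from bromide 15 adds to the hindered enone 11. It must add trans to the alkoxyvinyl arm.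

**15 ⇒ 13 ⇒ 12.** The C–Br bond and the enol O–C bond are cut. The commercial ynone 12 is O-alkylated and the enol ether is brominated and dehydrobrominated; the forward sequence must deliver the Z isomer.

**11 ⇒ 9 + 10; 9 ⇒ 8 ⇒ 7 ⇒ 6.** The vinyl C–O bond is cut (stereoretentive copper coupling with alcohol 10), then C5=C6 (iodo-olefination of aldehyde 8). The aldehyde comes from the allyl group by one-position isomerisation (7) and ozonolysis. This is longer than a Wittig enol-ether synthesis but fixes the E geometry, on which C6 depends.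

**6 ⇒ 4 ⇒ 3 ⇒ 1 + 2.** The enone comes from dehydrogenation, and the C4–allyl bond from a catalytic asymmetric decarboxylative allylation. The symmetric ketone 1 has only one possible enolate, so regiochemistry is not an issue, and this step is the sole source of absolute configuration.

## Roads not taken

**Alternative 1:** The cut is C7–C11. The ten-membered C7 ketone A1, which carries a 2-bromoacrylate on O6, would be treated with CrCl2 and catalytic NiCl2. The vinylchromium adds to the ketone and gives the 8-O-triethylsilyl ether of the target A2, which is the same compound as 32 of the present route.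
- Merits: one bond closes the lactone, creates the C7 carbinol and installs the methylene group, with no carbon monoxide and no late unmasking of O7. In these respects the road to A2 is better than the chosen endgame.
- Weak points: A1 already needs the complete ring, both olefins and C6, C8 and C9, so the hardest part of the problem is postponed. The ketone of A1 is flanked by two epimerisable α-oxygenated centres and is open to reductive cleavage by divalent chromium. Ketones are poor acceptors in this addition, and the C7 face is set only by ring conformation.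
- Comparison: the chosen plan offers a single step that makes the ring, both olefin geometries, C6 and C7, with C7 tied to a defined olefin geometry.

**Alternative 2:** The cut is C7–C8. The open-chain dioxinone A3, which carries an allylic bromide and a C8 aldehyde, would be reduced with CrCl2. The oxygen-bearing γ-carbon of the allylchromium adds to the aldehyde and gives the spiro-dioxanone macrocycle A4.
- Merits: it is the most convergent route. The ring, C7, C8 and the methylene group appear together, and the C8 hydroxyl of A4 is obtained directly, where the chosen route spends three steps on it.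
- Weak points: the ring is closed end to end under dilution against transannular strain. Both trisubstituted olefins must be built into the chain of A3. A fully substituted carbon attacks a hindered, epimerisable α-acyloxy aldehyde, and two stereocentres form in a medium-ring transition state with no dependable model. The acetonide of A4 must later be exchanged for the O6 lactone under acid.
- Comparison: the chosen plan offers ring expansion without dilution and olefin geometries that are secured by the six-membered ring and the chair.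

**Alternative 3:** The cut is C2–C3. The allylic sulfone/allylic bromide A5 would be deprotonated with KN(SiMe3)2 to close the ring as the sulfone A6.
- Merits: no stereocentre is at stake in the closure, the reaction type is well established for medium rings, and the tetrad could be made beforehand by reliable acyclic methods. In stereochemical certainty it is at least as good as the chosen plan.
- Weak points: SN2 competes with SN2′. The sulfone anion of A5 is vinylogous to the C9 ether and can expel it. The sulfone of A6 must be removed reductively next to two olefins and a silylalkyne. Both trisubstituted olefins and the whole tetrad need a long linear chain synthesis.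
- Comparison: the chosen plan is much shorter to the ring, with one catalytic asymmetric step feeding all four stereocentres.

Key step: step 11

**Remark (descriptors).** CIP descriptors at C7 and C8 change with the neighbouring substituents along the route; no centre is inverted after it is formed.

**Remark (assumption).** The (R)-configured phosphinooxazoline ligand is taken to give the (R)-quaternary centre with the 2,6-dimethyl substrate, as the (S)-ligand gives the (S)-centre in the 2-methyl series.

**Remark (enolate geometry).** Deprotonation of ketone 21 inside the ten-membered ring is taken to give the enolate with C7 and C10 cis across C8=C9; the geometry has no consequence because C8 is taken to the carbonyl level in step 13.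

## Steps

Step 1
Reactants: 1 2,6-dimethylcyclohexanone; 2 allyl chloroformate
Product: 3 allyl 2,6-dimethylcyclohex-1-en-1-yl carbonate
Conditions: LiN(SiMe3)2, TMEDA, THF, 0 °C; then 2, −78 °C
Reagents that add atoms: none
Why: O-acylation of the only possible enolate of the symmetric ketone gives the allyl enol carbonate; the amine additive favours reaction at oxygen.

Step 2
Reactants: 3 allyl 2,6-dimethylcyclohex-1-en-1-yl carbonate
Product: 4 (2R)-2-allyl-2,6-dimethylcyclohexanone
Conditions: Pd2(dba)3 (2.5 mol%), (R)-t-Bu-PHOX (6 mol%), THF, 25 °C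
Reagents that add atoms: none
Why: Decarboxylative asymmetric allylic alkylation: zerovalent palladium ionises the carbonate, CO2 is lost and the enolate is allylated inside the chiral ligand sphere, which sets the quaternary centre (later C4). The C6 methine epimers are both carried on because that centre is erased in step 3.

Step 3
Reactants: 4 (2R)-2-allyl-2,6-dimethylcyclohexanone
Product: 6 (6R)-6-allyl-2,6-dimethylcyclohex-2-en-1-one, via trimethylsilyl enol ether 5 (not isolated)
Conditions: LiN(i-Pr)2, THF, −78 → 0 °C; Me3SiCl; then Pd(OAc)2, MeCN, 25 °C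
Reagents that add atoms: none
Why: Saegusa–Ito dehydrogenation; only one side of the ketone can enolise, and β-hydride elimination from the divalent palladium enolate gives the endocyclic 2-methyl enone.

Step 4
Reactants: 6 (6R)-6-allyl-2,6-dimethylcyclohex-2-en-1-one
Product: 7 (6R)-2,6-dimethyl-6-[(E)-prop-1-en-1-yl]cyclohex-2-en-1-one
Conditions: PdCl2(MeCN)2 (cat.), toluene, 60 °C
Reagents that add atoms: none
Why: Metal-hydride olefin isomerisation moves the terminal double bond one position inward and stops there because the next carbon is quaternary.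

Step 5
Reactants: 7 (6R)-2,6-dimethyl-6-[(E)-prop-1-en-1-yl]cyclohex-2-en-1-one
Product: 8 (1R)-1,3-dimethyl-2-oxocyclohex-3-ene-1-carbaldehyde
Conditions: O3, CH2Cl2, −78 °C (indicator end-point); then Me2S
Reagents that add atoms: ozone, [O-][O+]=O
Why: Ozonolysis is selective for the electron-rich disubstituted olefin over the electron-poor enone double bond; the sensitive β-keto aldehyde is used crude.

Step 6
Reactants: 8 (1R)-1,3-dimethyl-2-oxocyclohex-3-ene-1-carbaldehyde
Product: 9 (6R)-6-[(E)-2-iodoethenyl]-2,6-dimethylcyclohex-2-en-1-one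
Conditions: CrCl2, CHI3, THF, 0 → 25 °C
Reagents that add atoms: iodoform, IC(I)I
Why: Takai iodo-olefination; the geminal dichromium species made from iodoform and divalent chromium adds to the aldehyde only and eliminates to the E-vinyl iodide.

Step 7
Reactants: 9 (6R)-6-[(E)-2-iodoethenyl]-2,6-dimethylcyclohex-2-en-1-one; 10 4-methoxybenzyl alcohol
Product: 11 (6R)-6-[(E)-2-(4-methoxybenzyloxy)ethenyl]-2,6-dimethylcyclohex-2-en-1-one
Conditions: CuI (10 mol%), 3,4,7,8-tetramethyl-1,10-phenanthroline (20 mol%), Cs2CO3, toluene, 80 °C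
Reagents that add atoms: none
Why: Ullmann-type copper-catalysed C–O coupling of a vinyl iodide with a primary alcohol proceeds with retention, so the E geometry of step 6 is kept in the enol ether.

Step 8
Reactants: 12 4-(trimethylsilyl)but-3-yn-2-one
Product: 13 2-(methoxymethoxy)-4-(trimethylsilyl)but-1-en-3-yne
Conditions: KN(SiMe3)2, THF/DMPU, −78 °C; then MeOCH2Cl
Reagents that add atoms: chloromethyl methyl ether, COCCl
Why: A potassium enolate in a polar medium is alkylated at oxygen by the hard chloromethyl ether, giving the enol acetal.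

Step 9
Reactants: 13 2-(methoxymethoxy)-4-(trimethylsilyl)but-1-en-3-yne
Product: 15 (Z)-1-bromo-2-(methoxymethoxy)-4-(trimethylsilyl)but-1-en-3-yne, via dibromide 14 (not isolated)
Conditions: Br2, CH2Cl2, −78 °C; then DBU, −78 → 0 °C
Reagents that add atoms: bromine, BrBr
Why: Bromine adds to the enol ether double bond (far more nucleophilic than the silylalkyne) and base-induced dehydrobromination returns the β-bromo enol ether. The Z isomer (Br cis to O) should predominate by the cis preference of vicinal halogen/oxygen substituents; it is separated from any E isomer and the geometry is to be checked by NOE.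

Step 10
Reactants: 15 (Z)-1-bromo-2-(methoxymethoxy)-4-(trimethylsilyl)but-1-en-3-yne; 11 (6R)-6-[(E)-2-(4-methoxybenzyloxy)ethenyl]-2,6-dimethylcyclohex-2-en-1-one
Product: 18 (1R,6R)-6-[(E)-2-(4-methoxybenzyloxy)ethenyl]-1-[(Z)-2-(methoxymethoxy)-4-(trimethylsilyl)but-1-en-3-yn-1-yl]-2,6-dimethylcyclohex-2-en-1-ol, via vinyllithium 16 (not isolated), via alkenylcerium dichloride 17 (not isolated)
Conditions: t-BuLi (2 equiv), Et2O, −78 °C; CeCl3, THF, −78 °C; then 11, −78 °C
Reagents that add atoms: none
Why: Bromine–lithium exchange is stereoretentive, and the cis-β-alkoxy vinyllithium is chelated and does not eliminate; the cerium reagent adds 1,2 to the hindered enone without enolisation. Attack is expected anti to the alkoxyvinyl arm (Felkin–Anh: anti to the sp2 substituent, which is also the longer arm), giving the trans-dialkenyl carbinol. This ratio is not secure; any C1 epimer is removed by chromatography on base-washed silica.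

Step 11
Reactants: 18 (1R,6R)-6-[(E)-2-(4-methoxybenzyloxy)ethenyl]-1-[(Z)-2-(methoxymethoxy)-4-(trimethylsilyl)but-1-en-3-yn-1-yl]-2,6-dimethylcyclohex-2-en-1-ol
Product: 21 (1(10)Z,4E,6S,7S)-6-(4-methoxybenzyloxy)-7-(methoxymethoxy)-4,10-dimethyl-7-[(trimethylsilyl)ethynyl]cyclodeca-1(10),4-dien-9-one, via potassium alkoxide 19 (not isolated), via potassium enolate 20 (not isolated)
Conditions: KN(SiMe3)2, 18-crown-6, THF, −78 → 0 °C; then AcOH, THF, −78 °C
Reagents that add atoms: none
Why: Deprotonation gives alkoxide 19, whose oxyanion weakens the C4–C9 bond, and the 1,5-diene C6=C5–C4–C9–C8=C7 undergoes a concerted suprafacial [3,3] shift to enolate 20, which is protonated cold to 21; the closest known reaction type is the anionic oxy-Cope rearrangement of 1,2-dialkenylcyclohexanols to cyclodec-5-enones. The ten-membered ring is not closed end to end: it arises by four-atom ring expansion of the cyclohexene as C4–C9 breaks and C6–C7 forms, so no dilution is needed. In the trans-dialkenyl isomer only the chair with both ring bonds (C4–C3 and C9–C10) equatorial can be reached; C3 equatorial makes C4=C5 E, and the cyclohexene has already fixed C1=C10 as Z. C6 is set by the E-enol ether, which places the benzyloxy group equatorial on the chair whose sense is dictated by the (R)-centre C4. C7 is set on the same chair by the Z-enol ether, which places the methoxymethoxy group axial and the alkynyl group equatorial; both new centres therefore come from C4 through olefin geometry. The step needs chair over boat, which is favoured because no carbon substituent is axial at a bond-forming terminus. It also needs rearrangement to outrun loss of methoxymethoxide from 20, where the C7–O bond is β to the enolate and roughly aligned with it; this is answered by low temperature, a short reaction time and the cold acidic quench.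

Step 12
Reactants: 21 (1(10)Z,4E,6S,7S)-6-(4-methoxybenzyloxy)-7-(methoxymethoxy)-4,10-dimethyl-7-[(trimethylsilyl)ethynyl]cyclodeca-1(10),4-dien-9-one
Product: 23 (1(10)Z,4E,6S,7R,8RS)-8-hydroxy-6-(4-methoxybenzyloxy)-7-(methoxymethoxy)-4,10-dimethyl-7-[(trimethylsilyl)ethynyl]cyclodeca-1(10),4-dien-9-one, via sodium enolate 22 (not isolated)
Conditions: NaN(SiMe3)2, THF, −78 °C; then 2-(phenylsulfonyl)-3-phenyloxaziridine, −78 °C; AcOH
Reagents that add atoms: 2-(phenylsulfonyl)-3-phenyloxaziridine, O=S(=O)(c1ccccc1)N1OC1c1ccccc1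
Why: Kinetic deprotonation of the isolated ketone 21 on its only α-CH2 side (C8; C10 is olefinic) gives sodium enolate 22, and oxygen transfer from the N-sulfonyloxaziridine (Davis enolate hydroxylation, for which the sodium enolate is the usual choice) raises C8 to the alcohol level. Enolate geometry and the C8 configuration do not matter because the centre is erased in step 13, so both epimers are carried on.

Step 13
Reactants: 23 (1(10)Z,4E,6S,7R,8RS)-8-hydroxy-6-(4-methoxybenzyloxy)-7-(methoxymethoxy)-4,10-dimethyl-7-[(trimethylsilyl)ethynyl]cyclodeca-1(10),4-dien-9-one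
Product: 24 (1(10)Z,4E,6S,7S)-6-(4-methoxybenzyloxy)-7-(methoxymethoxy)-4,10-dimethyl-7-[(trimethylsilyl)ethynyl]cyclodeca-1(10),4-diene-8,9-dione
Conditions: Dess–Martin periodinane, NaHCO3, CH2Cl2, 0 → 25 °C
Reagents that add atoms: none
Why: Periodinane oxidation of the α-hydroxy ketone gives the 1,2-dione, which cannot tautomerise because C7 is quaternary and C10 is olefinic.

Step 14
Reactants: 24 (1(10)Z,4E,6S,7S)-6-(4-methoxybenzyloxy)-7-(methoxymethoxy)-4,10-dimethyl-7-[(trimethylsilyl)ethynyl]cyclodeca-1(10),4-diene-8,9-dione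
Product: 25 (1(10)Z,4E,6S,7R,8R)-8-hydroxy-6-(4-methoxybenzyloxy)-7-(methoxymethoxy)-4,10-dimethyl-7-[(trimethylsilyl)ethynyl]cyclodeca-1(10),4-dien-9-one
Conditions: NaBH4 (0.3 equiv), EtOH/THF, −78 °C
Reagents that add atoms: none
Why: The non-conjugated C8 carbonyl is the more electrophilic of the two and should be reduced first by a small hydride under non-chelating protic conditions. Felkin–Anh/Cornforth control puts hydride anti to the C7–O bond, past the slim alkynyl group, which gives the 7,8-syn alcohol with C8 as in the target.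

Step 15
Reactants: 25 (1(10)Z,4E,6S,7R,8R)-8-hydroxy-6-(4-methoxybenzyloxy)-7-(methoxymethoxy)-4,10-dimethyl-7-[(trimethylsilyl)ethynyl]cyclodeca-1(10),4-dien-9-one
Product: 27 (1(10)Z,4E,6S,7R,8S,9S)-7-ethynyl-6-(4-methoxybenzyloxy)-7-(methoxymethoxy)-4,10-dimethylcyclodeca-1(10),4-diene-8,9-diol, via silylalkyne diol 26 (not isolated)
Conditions: Zn(BH4)2, Et2O, −40 → −20 °C; then MeOH, K2CO3, 25 °C
Reagents that add atoms: none
Why: Zinc bridges O8 and the C9 carbonyl, and hydride enters 1,2 from the side of H8, away from the quaternary C7, giving the 8,9-anti diol (chelation-controlled reduction); this also places O9 anti to O7. Methanolic carbonate then removes the alkynyl silyl group (protodesilylation) while no ester is present.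

Step 16
Reactants: 27 (1(10)Z,4E,6S,7R,8S,9S)-7-ethynyl-6-(4-methoxybenzyloxy)-7-(methoxymethoxy)-4,10-dimethylcyclodeca-1(10),4-diene-8,9-diol
Product: 28 (1(10)Z,4E,6S,7R,8S,9S)-7-ethynyl-8-hydroxy-6-(4-methoxybenzyloxy)-7-(methoxymethoxy)-4,10-dimethylcyclodeca-1(10),4-dien-9-yl 2-methylpropanoate
Conditions: (i-PrCO)2O (1.05 equiv), Et3N, DMAP (cat.), CH2Cl2, −40 → 0 °C
Reagents that add atoms: isobutyric anhydride, CC(C)C(=O)OC(=O)C(C)C
Why: Nucleophile-catalysed acylation selects the allylic C9 hydroxyl over the C8 hydroxyl, which is neopentyl-like beside the quaternary C7; acyl migration would favour the same ester.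

Step 17
Reactants: 28 (1(10)Z,4E,6S,7R,8S,9S)-7-ethynyl-8-hydroxy-6-(4-methoxybenzyloxy)-7-(methoxymethoxy)-4,10-dimethylcyclodeca-1(10),4-dien-9-yl 2-methylpropanoate
Product: 29 (1(10)Z,4E,6S,7S,8S,9S)-7-ethynyl-6-(4-methoxybenzyloxy)-7-(methoxymethoxy)-4,10-dimethyl-8-(triethylsilyloxy)cyclodeca-1(10),4-dien-9-yl 2-methylpropanoate
Conditions: Et3SiOTf, 2,6-lutidine, CH2Cl2, −78 → 0 °C
Reagents that add atoms: triethylsilyl trifluoromethanesulfonate, CC[Si](CC)(CC)OS(=O)(=O)C(F)(F)F
Why: The silyl triflate silylates the hindered secondary alcohol under non-nucleophilic base, so no acyl migration occurs; O8 is blocked so that it cannot lactonise in step 19.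

Step 18
Reactants: 29 (1(10)Z,4E,6S,7S,8S,9S)-7-ethynyl-6-(4-methoxybenzyloxy)-7-(methoxymethoxy)-4,10-dimethyl-8-(triethylsilyloxy)cyclodeca-1(10),4-dien-9-yl 2-methylpropanoate
Product: 30 (1(10)Z,4E,6S,7S,8S,9S)-7-ethynyl-6-hydroxy-7-(methoxymethoxy)-4,10-dimethyl-8-(triethylsilyloxy)cyclodeca-1(10),4-dien-9-yl 2-methylpropanoate
Conditions: DDQ, CH2Cl2/pH 7 buffer, 0 °C
Reagents that add atoms: none
Why: Oxidative cleavage of the 4-methoxybenzyl ether (hydride abstraction, then hydrolysis of the hemiacetal) frees O6 alone; the buffer protects the silyl ether and the acetal.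

Step 19
Reactants: 30 (1(10)Z,4E,6S,7S,8S,9S)-7-ethynyl-6-hydroxy-7-(methoxymethoxy)-4,10-dimethyl-8-(triethylsilyloxy)cyclodeca-1(10),4-dien-9-yl 2-methylpropanoate
Product: 31 (1(10)Z,4E,6S,7S,8S,9S)-9-(isobutyryloxy)-7-(methoxymethoxy)-8-(triethylsilyloxy)germacra-1(10),4,11(13)-trien-12,6-olide
Conditions: PdCl2 (10 mol%), SnCl2 (10 mol%), PPh3 (20 mol%), CO (7 atm), MeCN, 65 °C
Reagents that add atoms: carbon monoxide, [C-]#[O+]
Why: Cyclocarbonylation of a homopropargylic alcohol: O6, CO and divalent palladium form an alkoxycarbonyl-palladium species that inserts the alkyne syn in a five-membered closure, and protonolysis releases the α-methylene lactone. O6 is the only free hydroxyl, and its gauche relation to the alkyne on C7 (from step 11) allows the trans ring fusion.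

Step 20
Reactants: 31 (1(10)Z,4E,6S,7S,8S,9S)-9-(isobutyryloxy)-7-(methoxymethoxy)-8-(triethylsilyloxy)germacra-1(10),4,11(13)-trien-12,6-olide
Product: 32 (1(10)Z,4E,6S,7S,8S,9S)-7-hydroxy-9-(isobutyryloxy)-8-(triethylsilyloxy)germacra-1(10),4,11(13)-trien-12,6-olide
Conditions: Me3SiOTf, 2,2′-bipyridyl, CH2Cl2, 0 °C; then H2O
Reagents that add atoms: none
Why: The silyl triflate–bipyridyl pair cleaves the acetal at its exposed methoxy end, and the pyridinium intermediate is hydrolysed by water to the tertiary alcohol. The medium is buffered and aprotic, which is intended to spare the diene, the allylic C–O bonds and the methylene lactone.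

Step 21
Reactants: 32 (1(10)Z,4E,6S,7S,8S,9S)-7-hydroxy-9-(isobutyryloxy)-8-(triethylsilyloxy)germacra-1(10),4,11(13)-trien-12,6-olide
Product: 33 (1(10)Z,4E,6S,7R,8S,9S)-7,8-dihydroxy-9-(isobutyryloxy)germacra-1(10),4,11(13)-trien-12,6-olide
Conditions: HF·pyridine, pyridine, THF, 0 °C
Reagents that add atoms: none
Why: Fluoride-driven Si–O cleavage in pyridine-buffered medium frees O8 without base, so the C9 ester should not migrate and the lactone should not be attacked.

## Compound list

1 | 2,6-dimethylcyclohexanone (cis/trans mixture) | CC1CCCC(C)C1=O | starting material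
2 | allyl chloroformate | C=CCOC(=O)Cl | starting material
3 | allyl 2,6-dimethylcyclohex-1-en-1-yl carbonate (racemic) | C=CCOC(=O)OC1=C(C)CCCC1C | intermediate
4 | (2R)-2-allyl-2,6-dimethylcyclohexanone (both C6 epimers) | C=CC[C@@]1(C)CCCC(C)C1=O | intermediate
5 | [(6R)-6-allyl-2,6-dimethylcyclohex-1-en-1-yl]oxy(trimethyl)silane | C=CC[C@@]1(C)CCCC(C)=C1O[Si](C)(C)C | intermediate
6 | (6R)-6-allyl-2,6-dimethylcyclohex-2-en-1-one | C=CC[C@@]1(C)CCC=C(C)C1=O | intermediate
7 | (6R)-2,6-dimethyl-6-[(E)-prop-1-en-1-yl]cyclohex-2-en-1-one | C/C=C/[C@@]1(C)CCC=C(C)C1=O | intermediate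
8 | (1R)-1,3-dimethyl-2-oxocyclohex-3-ene-1-carbaldehyde | O=C[C@@]1(C)CCC=C(C)C1=O | intermediate
9 | (6R)-6-[(E)-2-iodoethenyl]-2,6-dimethylcyclohex-2-en-1-one | I/C=C/[C@@]1(C)CCC=C(C)C1=O | intermediate
10 | 4-methoxybenzyl alcohol | COc1ccc(CO)cc1 | starting material
11 | (6R)-6-[(E)-2-(4-methoxybenzyloxy)ethenyl]-2,6-dimethylcyclohex-2-en-1-one | COc1ccc(CO/C=C/[C@@]2(C)CCC=C(C)C2=O)cc1 | intermediate
12 | 4-(trimethylsilyl)but-3-yn-2-one | CC(=O)C#C[Si](C)(C)C | starting material
13 | 2-(methoxymethoxy)-4-(trimethylsilyl)but-1-en-3-yne | C=C(OCOC)C#C[Si](C)(C)C | intermediate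
14 | 1,2-dibromo-2-(methoxymethoxy)-4-(trimethylsilyl)but-3-yne (racemic) | BrCC(Br)(OCOC)C#C[Si](C)(C)C | intermediate
15 | (Z)-1-bromo-2-(methoxymethoxy)-4-(trimethylsilyl)but-1-en-3-yne | Br/C=C(\OCOC)C#C[Si](C)(C)C | intermediate
16 | (Z)-[2-(methoxymethoxy)-4-(trimethylsilyl)but-1-en-3-yn-1-yl]lithium | [Li]/C=C(\OCOC)C#C[Si](C)(C)C | intermediate
17 | (Z)-[2-(methoxymethoxy)-4-(trimethylsilyl)but-1-en-3-yn-1-yl]cerium dichloride | Cl[Ce](Cl)/C=C(\OCOC)C#C[Si](C)(C)C | intermediate
18 | (1R,6R)-6-[(E)-2-(4-methoxybenzyloxy)ethenyl]-1-[(Z)-2-(methoxymethoxy)-4-(trimethylsilyl)but-1-en-3-yn-1-yl]-2,6-dimethylcyclohex-2-en-1-ol | O[C@]1(/C=C(/C#C[Si](C)(C)C)OCOC)C(C)=CCC[C@]1(C)/C=C/OCc1ccc(OC)cc1 | intermediate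
19 | potassium (1R,6R)-alkoxide of 18 | [K+].[O-][C@]1(/C=C(/C#C[Si](C)(C)C)OCOC)C(C)=CCC[C@]1(C)/C=C/OCc1ccc(OC)cc1 | intermediate
20 | potassium (1(10)Z,4E,8Z,6S,7S)-6-(4-methoxybenzyloxy)-7-(methoxymethoxy)-4,10-dimethyl-7-[(trimethylsilyl)ethynyl]cyclodeca-1(10),4,8-trien-9-olate (O9 cis to C7) | [K+].COc1ccc(CO[C@H]2/C=C(\C)CC/C=C(/C)\C([O-])=C\[C@]2(OCOC)C#C[Si](C)(C)C)cc1 | intermediate
21 | (1(10)Z,4E,6S,7S)-6-(4-methoxybenzyloxy)-7-(methoxymethoxy)-4,10-dimethyl-7-[(trimethylsilyl)ethynyl]cyclodeca-1(10),4-dien-9-one | COc1ccc(CO[C@H]2/C=C(\C)CC/C=C(/C)C(=O)C[C@]2(OCOC)C#C[Si](C)(C)C)cc1 | intermediate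
22 | sodium (1(10)Z,4E,8E,6S,7S)-6-(4-methoxybenzyloxy)-7-(methoxymethoxy)-4,10-dimethyl-7-[(trimethylsilyl)ethynyl]cyclodeca-1(10),4,8-trien-9-olate (O9 trans to C7; C7 and C10 cis) | [Na+].COc1ccc(CO[C@H]2/C=C(\C)CC/C=C(/C)\C([O-])=C/[C@]2(OCOC)C#C[Si](C)(C)C)cc1 | intermediate
23 | (1(10)Z,4E,6S,7R,8RS)-8-hydroxy-6-(4-methoxybenzyloxy)-7-(methoxymethoxy)-4,10-dimethyl-7-[(trimethylsilyl)ethynyl]cyclodeca-1(10),4-dien-9-one (both C8 epimers) | COc1ccc(CO[C@H]2/C=C(\C)CC/C=C(/C)C(=O)C(O)[C@]2(OCOC)C#C[Si](C)(C)C)cc1 | intermediate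
24 | (1(10)Z,4E,6S,7S)-6-(4-methoxybenzyloxy)-7-(methoxymethoxy)-4,10-dimethyl-7-[(trimethylsilyl)ethynyl]cyclodeca-1(10),4-diene-8,9-dione | COc1ccc(CO[C@H]2/C=C(\C)CC/C=C(/C)C(=O)C(=O)[C@]2(OCOC)C#C[Si](C)(C)C)cc1 | intermediate
25 | (1(10)Z,4E,6S,7R,8R)-8-hydroxy-6-(4-methoxybenzyloxy)-7-(methoxymethoxy)-4,10-dimethyl-7-[(trimethylsilyl)ethynyl]cyclodeca-1(10),4-dien-9-one (C8 as in the target) | COc1ccc(CO[C@H]2/C=C(\C)CC/C=C(/C)C(=O)[C@H](O)[C@]2(OCOC)C#C[Si](C)(C)C)cc1 | intermediate
26 | (1(10)Z,4E,6S,7R,8S,9S)-6-(4-methoxybenzyloxy)-7-(methoxymethoxy)-4,10-dimethyl-7-[(trimethylsilyl)ethynyl]cyclodeca-1(10),4-diene-8,9-diol | COc1ccc(CO[C@H]2/C=C(\C)CC/C=C(/C)[C@H](O)[C@H](O)[C@]2(OCOC)C#C[Si](C)(C)C)cc1 | intermediate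
27 | (1(10)Z,4E,6S,7R,8S,9S)-7-ethynyl-6-(4-methoxybenzyloxy)-7-(methoxymethoxy)-4,10-dimethylcyclodeca-1(10),4-diene-8,9-diol | COc1ccc(CO[C@H]2/C=C(\C)CC/C=C(/C)[C@H](O)[C@H](O)[C@]2(OCOC)C#C)cc1 | intermediate
28 | (1(10)Z,4E,6S,7R,8S,9S)-7-ethynyl-8-hydroxy-6-(4-methoxybenzyloxy)-7-(methoxymethoxy)-4,10-dimethylcyclodeca-1(10),4-dien-9-yl 2-methylpropanoate | COc1ccc(CO[C@H]2/C=C(\C)CC/C=C(/C)[C@H](OC(=O)C(C)C)[C@H](O)[C@]2(OCOC)C#C)cc1 | intermediate
29 | (1(10)Z,4E,6S,7S,8S,9S)-7-ethynyl-6-(4-methoxybenzyloxy)-7-(methoxymethoxy)-4,10-dimethyl-8-(triethylsilyloxy)cyclodeca-1(10),4-dien-9-yl 2-methylpropanoate | COc1ccc(CO[C@H]2/C=C(\C)CC/C=C(/C)[C@H](OC(=O)C(C)C)[C@H](O[Si](CC)(CC)CC)[C@]2(OCOC)C#C)cc1 | intermediate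
30 | (1(10)Z,4E,6S,7S,8S,9S)-7-ethynyl-6-hydroxy-7-(methoxymethoxy)-4,10-dimethyl-8-(triethylsilyloxy)cyclodeca-1(10),4-dien-9-yl 2-methylpropanoate | O[C@H]1/C=C(\C)CC/C=C(/C)[C@H](OC(=O)C(C)C)[C@H](O[Si](CC)(CC)CC)[C@]1(OCOC)C#C | intermediate
31 | (1(10)Z,4E,6S,7S,8S,9S)-9-(isobutyryloxy)-7-(methoxymethoxy)-8-(triethylsilyloxy)germacra-1(10),4,11(13)-trien-12,6-olide | C=C1C(=O)O[C@H]2/C=C(\C)CC/C=C(/C)[C@H](OC(=O)C(C)C)[C@H](O[Si](CC)(CC)CC)[C@]12OCOC | intermediate
32 | (1(10)Z,4E,6S,7S,8S,9S)-7-hydroxy-9-(isobutyryloxy)-8-(triethylsilyloxy)germacra-1(10),4,11(13)-trien-12,6-olide | C=C1C(=O)O[C@H]2/C=C(\C)CC/C=C(/C)[C@H](OC(=O)C(C)C)[C@H](O[Si](CC)(CC)CC)[C@]12O | intermediate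
33 | (1(10)Z,4E,6S,7R,8S,9S)-7,8-dihydroxy-9-(isobutyryloxy)germacra-1(10),4,11(13)-trien-12,6-olide | C=C1C(=O)O[C@H]2/C=C(\C)CC/C=C(/C)[C@H](OC(=O)C(C)C)[C@H](O)[C@]12O | target

## Step count and least certain steps

Total: 21 steps. Longest linear sequence: 19 steps (steps 1–7 and 10–21); steps 8–9 make the side-chain reagent.

**Step 11 (key step).** The most likely failure is expulsion of methoxymethoxide from enolate 20 before the quench, since the C7–O bond is β to the enolate and roughly aligned with it. A competing boat transition state would also erode the C6/C7 relationship. Fallback: starting from 18, the alkoxide is formed with one equivalent of KN(SiMe3)2 and 18-crown-6 at −78 °C in the presence of a base-stable sulfonyloxaziridine without an oxaziridine C–H, such as (camphorsulfonyl)oxaziridine, and the mixture is warmed. Each enolate is then oxygenated as it forms and never accumulates. This gives 23 directly and rejoins the route at 23, where the C8 configuration is immaterial. No new compound is involved.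

**Step 14.** Hydride may be delivered to the C9 carbonyl first, or sodium bound to the acetal may reverse the facial sense at C8. Fallback: C8 is set by inversion instead of reduction, starting from 23. Any 25 already present in 23 is used as such. The other epimer, (1(10)Z,4E,6S,7R,8S)-8-hydroxy-6-(4-methoxybenzyloxy)-7-(methoxymethoxy)-4,10-dimethyl-7-[(trimethylsilyl)ethynyl]cyclodeca-1(10),4-dien-9-one F3, which peripheral oxygenation is expected to favour, is converted with Tf2O and pyridine at −30 °C into its 8-O-trifluoromethanesulfonate F4. KNO2 in DMF then displaces the triflate with inversion (Lattrell–Dax inversion; SN2 next to the carbonyl, no β-hydrogen on C7) and work-up gives 25, where the route resumes.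

**Step 9.** The dehydrobromination may give poor geometric control, and the E isomer would lead to the wrong C7 configuration. Fallback: starting from 12, Me3SiOTf and Et3N give 2-(trimethylsilyloxy)-4-(trimethylsilyl)but-1-en-3-yne F1, and N-bromosuccinimide converts it into 1-bromo-4-(trimethylsilyl)but-3-yn-2-one F2. F2 is enolised with LiN(SiMe3)2 at −78 °C, where the bromine is expected to sit cis to the metal-bound oxygen, and O-alkylated with MeOCH2Cl in THF/DMPU. The geometry is then set by the enolate and not by an elimination, and the route is rejoined at 15.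

**Step 19.** The alkyne beside a quaternary carbon may insert slowly, and at 65 °C with Lewis-acidic tin the diene or the silyl ether may suffer. Fallback: starting from 30, Mo(CO)3(CNt-Bu)3-catalysed hydrostannation with Bu3SnH places tin on the internal alkyne carbon and gives the 7-[1-(tributylstannyl)ethenyl] analogue of 30 F5. Iodine converts it into the 7-(1-iodoethenyl) analogue of 30 F6. Carbonylative lactonisation of this vinyl iodide (PdCl2(PPh3)2, CO at 1 atm, K2CO3, THF, 45 °C) through an acyl-palladium intermediate gives 31, where the route resumes.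

**Step 20.** The Lewis acid may ionise the allylic C6–O or C9–O bond of the finished lactone or start a transannular cyclisation. Fallback: the acetal is removed before the lactone exists, starting from 29. The same Me3SiOTf/2,2′-bipyridyl treatment gives the 7-hydroxy analogue of 29 F7, and DDQ then gives the 6,7-dihydroxy 8-O-triethylsilyl 9-isobutyrate F8. Cyclocarbonylation as in step 19 should prefer five-membered closure through O6 over four-membered closure through the tertiary O7, and gives 32, where the route resumes.

## Further compounds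

F0 | step 11 | none | none
F1 | step 9 | 2-(trimethylsilyloxy)-4-(trimethylsilyl)but-1-en-3-yne | C=C(O[Si](C)(C)C)C#C[Si](C)(C)C
F2 | step 9 | 1-bromo-4-(trimethylsilyl)but-3-yn-2-one | BrCC(=O)C#C[Si](C)(C)C
F3 | step 14 | (1(10)Z,4E,6S,7R,8S)-8-hydroxy-6-(4-methoxybenzyloxy)-7-(methoxymethoxy)-4,10-dimethyl-7-[(trimethylsilyl)ethynyl]cyclodeca-1(10),4-dien-9-one (C8 epimer of 25) | COc1ccc(CO[C@H]2/C=C(\C)CC/C=C(/C)C(=O)[C@@H](O)[C@]2(OCOC)C#C[Si](C)(C)C)cc1
F4 | step 14 | 8-O-trifluoromethanesulfonate of F3 | COc1ccc(CO[C@H]2/C=C(\C)CC/C=C(/C)C(=O)[C@@H](OS(=O)(=O)C(F)(F)F)[C@]2(OCOC)C#C[Si](C)(C)C)cc1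
F5 | step 19 | 7-[1-(tributylstannyl)ethenyl] analogue of 30 | O[C@H]1/C=C(\C)CC/C=C(/C)[C@H](OC(=O)C(C)C)[C@H](O[Si](CC)(CC)CC)[C@]1(OCOC)C(=C)[Sn](CCCC)(CCCC)CCCC
F6 | step 19 | 7-(1-iodoethenyl) analogue of 30 | O[C@H]1/C=C(\C)CC/C=C(/C)[C@H](OC(=O)C(C)C)[C@H](O[Si](CC)(CC)CC)[C@]1(OCOC)C(I)=C
F7 | step 20 | 7-hydroxy analogue of 29 (acetal removed) | COc1ccc(CO[C@H]2/C=C(\C)CC/C=C(/C)[C@H](OC(=O)C(C)C)[C@H](O[Si](CC)(CC)CC)[C@]2(O)C#C)cc1
F8 | step 20 | 7-ethynyl-6,7-dihydroxy-4,10-dimethyl-8-(triethylsilyloxy)cyclodeca-1(10),4-dien-9-yl 2-methylpropanoate | O[C@H]1/C=C(\C)CC/C=C(/C)[C@H](OC(=O)C(C)C)[C@H](O[Si](CC)(CC)CC)[C@]1(O)C#C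
A1 | alternative 1 | ten-membered C7 ketone with 6-O-(2-bromoacryloyl), 8-O-triethylsilyl and 9-O-isobutyryl groups | C=C(Br)C(=O)O[C@H]1/C=C(\C)CC/C=C(/C)[C@H](OC(=O)C(C)C)[C@H](O[Si](CC)(CC)CC)C1=O
A2 | alternative 1 | 8-O-triethylsilyl ether of the target (same compound as 32) | C=C1C(=O)O[C@H]2/C=C(\C)CC/C=C(/C)[C@H](OC(=O)C(C)C)[C@H](O[Si](CC)(CC)CC)[C@]12O
A3 | alternative 2 | open-chain 5-(bromomethyl)-2,2-dimethyl-1,3-dioxin-4-one with C6 silyl ether, C9 isobutyrate and C8 aldehyde | BrCC1=C(OC(C)(C)OC1=O)[C@@H](O[Si](C)(C)C(C)(C)C)/C=C(\C)CC/C=C(/C)[C@H](OC(=O)C(C)C)C=O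
A4 | alternative 2 | ten-membered ring spiro-fused at C7 to a 5-methylene-1,3-dioxan-4-one, with free C8 hydroxyl, C9 isobutyrate and C6 silyl ether | C=C1C(=O)OC(C)(C)O[C@]12[C@@H](O[Si](C)(C)C(C)(C)C)/C=C(\C)CC/C=C(/C)[C@H](OC(=O)C(C)C)[C@@H]2O
A5 | alternative 3 | open-chain C2 phenylsulfonyl / C3 bromide precursor with 6,7-acetonide, 8-O-silyl, 9-O-(4-methoxybenzyl) and 7-(trimethylsilylethynyl) groups | BrC/C(C)=C/[C@@H]1OC(C)(C)O[C@]1(C#C[Si](C)(C)C)[C@@H](O[Si](C)(C)C(C)(C)C)[C@@H](OCc1ccc(OC)cc1)/C(C)=C\CS(=O)(=O)c1ccccc1
A6 | alternative 3 | ten-membered 2-phenylsulfonyl 1(10)Z,4E-diene with the same protecting groups (either C2 epimer) | CC1(C)O[C@H]2/C=C(\C)CC(S(=O)(=O)c3ccccc3)/C=C(/C)[C@H](OCc3ccc(OC)cc3)[C@H](O[Si](C)(C)C(C)(C)C)[C@]2(O1)C#C[Si](C)(C)C
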